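**Retrosynthetic overview**

1. The target comes from (1S)-3-methoxy-1-nonadecylcyclohex-3-en-1-ol by α-selenenylation of the enol ether and selenoxide elimination; the enol ether fixes both the carbonyl carbon and the position of the C=C bond.
2. That cyclohexenol comes from a [2,3]-Wittig ring expansion of a 2-lithio-2-nonadecyl-5-(1-methoxyvinyl)oxolane, made by reductive lithiation of its 2-phenylsulfanyl precursor. The carbanion carbon (future carbinol carbon) bonds to the vinyl CH2 (future CH2 between carbinol and carbonyl carbons) as the allylic C5–O1 bond breaks.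
3. Enabling feature: ring oxygen O1 of the oxolane joins the lithium-bearing C2 to the allylic C5, and the C3–C4 bridge lets the 1-methoxyvinyl group on C5 reach C2 only on its own ring face. The (5R) centre is therefore relayed to the quaternary carbinol and is itself erased (it becomes sp2), while O1 becomes the tertiary OH.
4. The sulfide comes from Tebbe methylenation of a methyl ester, ketal to O,S-ketal exchange, and Grignard mono-addition of the C19 unit (from 1-bromononadecane) to the lactone carbonyl of (R)-5-oxooxolane-2-carboxylic acid (chiral pool, commercial in both enantiomeric forms).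
5. Ring order: the oxolane comes with the starting material and is a temporary ring; the cyclohexene, the only ring of the target, is formed in step 5 as the oxolane is opened.

Key step: step 5

Remark: magnesium and lithium salts of a product that are only protonated on work-up are counted with that product, and ketal-type centres that are destroyed later are carried as mixtures of epimers.

**Route**

Step 1
Reactants: 1 (2R)-5-oxooxolane-2-carboxylic acid; 2 1-bromononadecane
Product: 4 (2R)-5-hydroxy-5-nonadecyloxolane-2-carboxylic acid (cyclic hemiketal of the hydroxy keto acid), via nonadecylmagnesium bromide 3 (not isolated)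
Conditions: 2, Mg, THF, 50 °C; 1, t-BuMgCl (1.0 equiv), THF, −78 °C; then 3 (1.2 equiv), −78 → −40 °C; 1 M aq. HCl, 0 °C
Reagents that add atoms: none
Why: Grignard addition to a γ-lactone should stop at the magnesium hemiketal alkoxide at low temperature (as in additions to aldonolactones), the carboxyl group is masked in the flask as its unreactive magnesium carboxylate, and the stereocentre of 1 is not touched.

Step 2
Reactants: 4 (2R)-5-hydroxy-5-nonadecyloxolane-2-carboxylic acid
Product: 5 methyl (2R)-5-methoxy-5-nonadecyloxolane-2-carboxylate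
Conditions: MeOH, camphorsulfonic acid (0.1 equiv), 3 Å molecular sieves, 40 °C
Reagents that add atoms: methanol CO
Why: Fischer esterification with concurrent acid-catalysed conversion of the cyclic hemiketal into its methyl ketal should give a stable, chromatographable compound; the ketal centre forms as a mixture, which does not matter because it is made carbanionic later.

Step 3
Reactants: 5 methyl (2R)-5-methoxy-5-nonadecyloxolane-2-carboxylate
Product: 6 methyl (2R)-5-nonadecyl-5-(phenylsulfanyl)oxolane-2-carboxylate
Conditions: PhSH (1.3 equiv), BF3·OEt2 (0.3 equiv), CH2Cl2, −78 → −40 °C; Et3N quench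
Reagents that add atoms: thiophenol Sc1ccccc1
Why: Lewis-acid-catalysed ketal exchange through the tertiary cyclic oxocarbenium ion (thioglycosidation type) should give the O,S-ketal needed for reductive lithiation, and either epimer at the ketal carbon serves.

Step 4
Reactants: 6 methyl (2R)-5-nonadecyl-5-(phenylsulfanyl)oxolane-2-carboxylate
Product: 7 (5R)-5-(1-methoxyethenyl)-2-nonadecyl-2-(phenylsulfanyl)oxolane
Conditions: Tebbe reagent Cp2Ti(μ-CH2)(μ-Cl)AlMe2 (1.3 equiv), pyridine, THF–toluene, −40 → 0 °C; 15% aq. NaOH
Reagents that add atoms: Tebbe reagent Cp2Ti(μ-CH2)(μ-Cl)AlMe2 [CH2]=[Ti](C1C=CC=C1)C1C=CC=C1.C[Al](C)Cl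
Why: Tebbe methylenation of an ester should give the 1-methoxyvinyl ether without enolising the adjacent stereocentre, with pyridine and low temperature tempering the Lewis acidity toward the O,S-ketal.

Step 5
Reactants: 7 (5R)-5-(1-methoxyethenyl)-2-nonadecyl-2-(phenylsulfanyl)oxolane
Product: 9 (1S)-3-methoxy-1-nonadecylcyclohex-3-en-1-ol, via [(5R)-5-(1-methoxyethenyl)-2-nonadecyloxolan-2-yl]lithium 8 (not isolated)
Conditions: lithium 4,4'-di-tert-butylbiphenylide (2.2 equiv), THF, −78 °C, then −78 → −40 °C; H2O, −78 °C; wash with dilute aq. NaOH; Et3N-deactivated silica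
Reagents that add atoms: none
Why: Proposed new method: two-electron reductive cleavage of the C–S bond of the tertiary O,S-ketal by the arene radical anion gives the non-stabilised α-alkoxy organolithium 8, in which carbanion carbon, ring oxygen, allylic ring carbon and the 1-methoxyvinyl group form the five-atom array of a [2,3]-Wittig rearrangement; the closest known reaction type is the [2,3]-Wittig shift of α-alkoxy organolithiums generated by reductive lithiation of O,S-acetals or by tin–lithium exchange (Wittig–Still), here proposed with the carbanion inside the ring of a 2-vinyl cyclic ether so that the oxolane is expanded to a cyclohexene. The six-membered carbocycle closes in a 6-endo-trig SN2′-type mode (the attacked vinyl group lies inside the new ring) through the five-membered envelope of the sigmatropic shift, bridged by C3–C4 of the oxolane into a 7-oxabicyclo[2.2.1]heptene-like array in which the breaking allylic C–O bond lies nearly parallel to the π system. The new quaternary stereocentre is controlled by the (5R) centre alone: the two-atom vinyl bridge can reach the carbanion only on the ring face it occupies, so the new C–C bond forms cis to the breaking C–O bond and the configuration is relayed across the ring oxygen to give (S), whichever epimer of 8 reacts. The step needs the [2,3] shift to win over the [1,2] shift, over anionic cycloreversion of the lithiated oxolane (to a ketone enolate and 2-methoxybutadiene) and over protonation; the [1,2] path would lead to a strained cyclobutanol, and working at −78 to −40 °C, where non-stabilised α-alkoxy organolithiums already rearrange, is meant to keep cycloreversion slow. The methoxy group on the vinyl unit ends as a regiodefined enol ether that marks the future carbonyl carbon and the site of the later C=C bond.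

Step 6
Reactants: 9 (1S)-3-methoxy-1-nonadecylcyclohex-3-en-1-ol
Product: 10 (5S)-5-hydroxy-5-nonadecyl-2-(phenylselanyl)cyclohexan-1-one
Conditions: PhSeCl (1.05 equiv), pyridine (1.5 equiv), THF–H2O (10:1), −20 → 0 °C
Reagents that add atoms: benzeneselenenyl chloride Cl[Se]c1ccccc1; water O
Why: Electrophilic selenenylation of the enol ether at its β-carbon and hydrolysis of the resulting oxocarbenium ion should give the α-selanyl ketone regiospecifically; the selenide centre forms as a mixture and is removed in step 7.

Step 7
Reactants: 10 (5S)-5-hydroxy-5-nonadecyl-2-(phenylselanyl)cyclohexan-1-one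
Product: 12 (5S)-5-hydroxy-5-nonadecylcyclohex-2-en-1-one, via (5S)-5-hydroxy-5-nonadecyl-2-(benzeneseleninyl)cyclohexan-1-one 11 (not isolated)
Conditions: 30% aq. H2O2 (3 equiv), pyridine (2 equiv), CH2Cl2, 0 °C → rt
Reagents that add atoms: none
Why: Oxidation to the selenoxide and syn-elimination (selenoxide elimination) can only proceed away from the carbonyl carbon and should give the enone under cold, buffered conditions that spare the dehydration-prone tertiary β-hydroxy ketone.

**Compound list**

1 | (2R)-5-oxooxolane-2-carboxylic acid [(R)-5-oxotetrahydrofuran-2-carboxylic acid] | OC(=O)[C@H]1CCC(=O)O1 | starting material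
2 | 1-bromononadecane | CCCCCCCCCCCCCCCCCCCBr | starting material
3 | nonadecylmagnesium bromide | CCCCCCCCCCCCCCCCCCC[Mg]Br | intermediate
4 | (2R)-5-hydroxy-5-nonadecyloxolane-2-carboxylic acid | OC(=O)[C@H]1CCC(O)(CCCCCCCCCCCCCCCCCCC)O1 | intermediate
5 | methyl (2R)-5-methoxy-5-nonadecyloxolane-2-carboxylate | COC(=O)[C@H]1CCC(OC)(CCCCCCCCCCCCCCCCCCC)O1 | intermediate
6 | methyl (2R)-5-nonadecyl-5-(phenylsulfanyl)oxolane-2-carboxylate | COC(=O)[C@H]1CCC(Sc2ccccc2)(CCCCCCCCCCCCCCCCCCC)O1 | intermediate
7 | (5R)-5-(1-methoxyethenyl)-2-nonadecyl-2-(phenylsulfanyl)oxolane | COC(=C)[C@H]1CCC(Sc2ccccc2)(CCCCCCCCCCCCCCCCCCC)O1 | intermediate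
8 | [(5R)-5-(1-methoxyethenyl)-2-nonadecyloxolan-2-yl]lithium | COC(=C)[C@H]1CCC([Li])(CCCCCCCCCCCCCCCCCCC)O1 | intermediate
9 | (1S)-3-methoxy-1-nonadecylcyclohex-3-en-1-ol | CCCCCCCCCCCCCCCCCCC[C@]1(O)CCC=C(OC)C1 | intermediate
10 | (5S)-5-hydroxy-5-nonadecyl-2-(phenylselanyl)cyclohexan-1-one | CCCCCCCCCCCCCCCCCCC[C@]1(O)CCC([Se]c2ccccc2)C(=O)C1 | intermediate
11 | (5S)-5-hydroxy-5-nonadecyl-2-(benzeneseleninyl)cyclohexan-1-one | CCCCCCCCCCCCCCCCCCC[C@]1(O)CCC([Se](=O)c2ccccc2)C(=O)C1 | intermediate
12 | (5S)-5-hydroxy-5-nonadecylcyclohex-2-en-1-one | CCCCCCCCCCCCCCCCCCC[C@]1(O)CC=CC(=O)C1 | target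

**Step count and risks**

Total step count: 7. Longest linear sequence: 7 steps (from 1).

Steps most likely to fail:

Step 5 (proposed new method). The lithiated oxolane may fragment by anionic cycloreversion, be protonated before it rearranges, or react through a radical pair with erosion of the stereochemical relay. If the shift demands inversion at the lithium-bearing carbon, the epimer with lithium cis to the vinyl group may not react.

The fallback uses known reaction types, sets out from 5 and comes back at 10. Ester 5 is methylenated with the Tebbe reagent Cp2Ti(μ-CH2)(μ-Cl)AlMe2 as in step 4 to (5R)-2-methoxy-5-(1-methoxyethenyl)-2-nonadecyloxolane F1. Catalytic TMSOTf (2,6-di-tert-butyl-4-methylpyridine, CH2Cl2, −78 °C) ionises the ketal, and the enol ether adds to the cyclic oxocarbenium ion on the only face it can reach. This is an intramolecular Mukaiyama-type addition of an enol ether to a ketal (a Prins-type cyclisation); it forms the same C–C bond and relays the same stereocentre through the oxygen bridge. It should give (1R,4S)-2,2-dimethoxy-4-nonadecyl-7-oxabicyclo[2.2.1]heptane F2, which dilute aqueous HCl on work-up hydrolyses to (1R,4S)-4-nonadecyl-7-oxabicyclo[2.2.1]heptan-2-one F3. SmI2 (THF–MeOH, −78 °C) then cleaves the α-alkoxy ketone C–O bond reductively to (3S)-3-hydroxy-3-nonadecylcyclohexan-1-one F4. Kinetic enolisation away from the quaternary carbon (LiN(i-Pr)2, 2.2 equiv, THF, −78 °C) and PhSeBr give 10.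

Step 4. Lewis-acidic aluminium and titanium species may ionise the tertiary O,S-ketal and cause loss of thiophenol by elimination before or during methylenation.

The fallback builds the enol ether under purely basic conditions, sets out from 6 and comes back at 12. MeNHOMe·HCl with i-PrMgCl (THF, −20 °C) converts ester 6 into (2R)-N-methoxy-N-methyl-5-nonadecyl-5-(phenylsulfanyl)oxolane-2-carboxamide F5. MeMgBr (THF, 0 °C) gives 1-[(2R)-5-nonadecyl-5-(phenylsulfanyl)oxolan-2-yl]ethan-1-one F6. Kinetic enolisation at the methyl group with KN(SiMe3)2 and trapping with Et3SiCl (THF, −78 °C) give triethyl({1-[(2R)-5-nonadecyl-5-(phenylsulfanyl)oxolan-2-yl]ethenyl}oxy)silane F7. The reductive lithiation and [2,3] shift of step 5 then pass through {(5R)-2-nonadecyl-5-[1-(triethylsilyloxy)ethenyl]oxolan-2-yl}lithium F8 to (1S)-1-nonadecyl-3-[(triethylsilyl)oxy]cyclohex-3-en-1-ol F9. A Saegusa–Ito dehydrogenation (Pd(OAc)2, MeCN, rt) leads directly to 12.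

Step 1. The Grignard reagent may over-add to the ring-opened ketone, attack the carboxylate, or enolise the lactone.

The fallback replaces direct addition by a Weinreb ketone synthesis, sets out from 1 and comes back at 5. Acid 1 is protected with isobutene (cat. H2SO4, CH2Cl2) as tert-butyl (2R)-5-oxooxolane-2-carboxylate F10. MeNHOMe·HCl with AlMe3 (CH2Cl2, 0 °C) opens the lactone to tert-butyl (2R)-2-hydroxy-5-[methoxy(methyl)amino]-5-oxopentanoate F11. Grignard reagent 3 (2.2 equiv, THF, −20 °C) gives tert-butyl (2R)-2-hydroxy-5-oxotetracosanoate F12 through the stable chelated adduct, which cannot over-add. HCl in MeOH (from AcCl, rt) removes the tert-butyl group and forms the methyl ester and cyclic methyl ketal 5.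

Further compounds
F1 | step 5 | (5R)-2-methoxy-5-(1-methoxyethenyl)-2-nonadecyloxolane | COC(=C)[C@H]1CCC(OC)(CCCCCCCCCCCCCCCCCCC)O1
F2 | step 5 | (1R,4S)-2,2-dimethoxy-4-nonadecyl-7-oxabicyclo[2.2.1]heptane | CCCCCCCCCCCCCCCCCCC[C@@]12CC[C@@H](O1)C(OC)(OC)C2
F3 | step 5 | (1R,4S)-4-nonadecyl-7-oxabicyclo[2.2.1]heptan-2-one | CCCCCCCCCCCCCCCCCCC[C@@]12CC[C@@H](O1)C(=O)C2
F4 | step 5 | (3S)-3-hydroxy-3-nonadecylcyclohexan-1-one | CCCCCCCCCCCCCCCCCCC[C@]1(O)CCCC(=O)C1
F5 | step 4 | (2R)-N-methoxy-N-methyl-5-nonadecyl-5-(phenylsulfanyl)oxolane-2-carboxamide | CON(C)C(=O)[C@H]1CCC(Sc2ccccc2)(CCCCCCCCCCCCCCCCCCC)O1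
F6 | step 4 | 1-[(2R)-5-nonadecyl-5-(phenylsulfanyl)oxolan-2-yl]ethan-1-one | CC(=O)[C@H]1CCC(Sc2ccccc2)(CCCCCCCCCCCCCCCCCCC)O1
F7 | step 4 | triethyl({1-[(2R)-5-nonadecyl-5-(phenylsulfanyl)oxolan-2-yl]ethenyl}oxy)silane | CC[Si](CC)(CC)OC(=C)[C@H]1CCC(Sc2ccccc2)(CCCCCCCCCCCCCCCCCCC)O1
F8 | step 4 | {(5R)-2-nonadecyl-5-[1-(triethylsilyloxy)ethenyl]oxolan-2-yl}lithium | CC[Si](CC)(CC)OC(=C)[C@H]1CCC([Li])(CCCCCCCCCCCCCCCCCCC)O1
F9 | step 4 | (1S)-1-nonadecyl-3-[(triethylsilyl)oxy]cyclohex-3-en-1-ol | CCCCCCCCCCCCCCCCCCC[C@]1(O)CCC=C(O[Si](CC)(CC)CC)C1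
F10 | step 1 | tert-butyl (2R)-5-oxooxolane-2-carboxylate | CC(C)(C)OC(=O)[C@H]1CCC(=O)O1
F11 | step 1 | tert-butyl (2R)-2-hydroxy-5-[methoxy(methyl)amino]-5-oxopentanoate | CON(C)C(=O)CC[C@@H](O)C(=O)OC(C)(C)C
F12 | step 1 | tert-butyl (2R)-2-hydroxy-5-oxotetracosanoate | CCCCCCCCCCCCCCCCCCCC(=O)CC[C@@H](O)C(=O)OC(C)(C)C
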